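**Retrosynthetic overview**
- The strategy rests on the C6(O)–C7–C8(O) triad of the ten-membered carbocycle, where C7 also carries the exocyclic C11=C13 methylene of the fused five-membered 8,12-lactone. This is the retron of an allyl transfer from a C13-metalated butenolide (γ-carbon C7) to a C6 aldehyde.
- Backwards: C6 acetate and C4–C5 oxirane (hydroxyl-directed epoxidation) ⇒ C6–C7 bond (intramolecular CrCl2 Barbier allylation) ⇒ butenolide C7=C11 (ring-closing metathesis, styrene lost) ⇒ C8–O ester of 2-(bromomethyl)acrylic acid.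
- The remaining ring carbons, C8–C9–C10(C14)=C1–C2(O) and C3–C4(C15)=C5–C6, are the same five-carbon unit used twice. Both C8–C9 and C2–C3 come from one catalytic asymmetric vinylogous Mukaiyama aldol of the silyl dienolate of methyl 3-methylbut-2-enoate, starting at cinnamaldehyde.
- Ring order: butenolide (step 12), then ten-membered carbocycle (step 13), then oxirane (step 14).

Key step: step 13

Remark on the chemistry: germacrane numbering is used for all intermediates; the bisphosphoramide is the pentane-1,5-diyl-linked dimer [(C22H18N2)P(O)N(CH3)]2(CH2)5 built from N,N'-dimethyl-1,1'-binaphthyl-2,2'-diamine, and the enantiomer that sends the dienolate to the aldehyde Si face is assumed to be the (S,S)-form, to be confirmed on compound 6 by Mosher ester analysis (the antipode is used otherwise).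

**Route**

Step 1
Reactants: 1 methyl 3-methylbut-2-enoate
Product: 3 1-methoxy-3-methyl-1-(tert-butyldimethylsilyloxy)buta-1,3-diene, via lithium dienolate 2 (not isolated)
Conditions: LDA (1.1 equiv), THF, −78 °C; t-BuMe2SiCl, DMPU, −78 °C to rt; distillation
Reagents that add atoms: tert-butyldimethylsilyl chloride, CC(C)(C)[Si](C)(C)Cl; lithium diisopropylamide, CC(C)[N-]C(C)C.[Li+] (lithium only in intermediate 2)
Why: Kinetic γ-deprotonation of the enoate gives the cross-conjugated lithium dienolate, which the hard silyl chloride traps on oxygen (O-silylation to a silyl ketene acetal); no stereocentre is formed and the ketene acetal geometry is irrelevant to the later γ-attack.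

Step 2
Reactants: 4 (E)-cinnamaldehyde; 3 1-methoxy-3-methyl-1-(tert-butyldimethylsilyloxy)buta-1,3-diene
Product: 6 methyl (2E,5S,6E)-5-hydroxy-3-methyl-7-phenylhepta-2,6-dienoate, via trichlorosilyl ether 5 (not isolated)
Conditions: SiCl4 (1.1 equiv), (S,S)-bisphosphoramide (2 mol%), i-Pr2NEt (10 mol%), CH2Cl2, −78 °C; aqueous NaHCO3
Reagents that add atoms: silicon tetrachloride, Cl[Si](Cl)(Cl)Cl (silicon and chlorine only in intermediate 5)
Why: Lewis-base-activated vinylogous Mukaiyama aldol in which the phosphoramide-bound trichlorosilyl cation activates the aldehyde, the dienolate reacts only through its unhindered γ-CH2 in 1,2-fashion, the chiral pocket exposes the Si face so that the C8 carbinol is formed (S), and the s-trans dienolate delivers the (E)-enoate.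

Step 3
Reactants: 6 methyl (2E,5S,6E)-5-hydroxy-3-methyl-7-phenylhepta-2,6-dienoate
Product: 7 methyl (2E,5S,6E)-5-(tert-butyldimethylsilyloxy)-3-methyl-7-phenylhepta-2,6-dienoate
Conditions: t-BuMe2SiCl, imidazole, DMF, rt
Reagents that add atoms: tert-butyldimethylsilyl chloride, CC(C)(C)[Si](C)(C)Cl
Why: Imidazole-promoted silylation of the secondary allylic alcohol masks O8 for the hydride and Lewis acid steps that follow and does not touch the stereocentre.

Step 4
Reactants: 7 methyl (2E,5S,6E)-5-(tert-butyldimethylsilyloxy)-3-methyl-7-phenylhepta-2,6-dienoate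
Product: 8 (2E,5S,6E)-5-(tert-butyldimethylsilyloxy)-3-methyl-7-phenylhepta-2,6-dien-1-ol
Conditions: i-Bu2AlH (2.2 equiv), CH2Cl2, −78 °C; Rochelle salt
Reagents that add atoms: none
Why: Hydride reduction of the conjugated ester by 1,2-addition gives the primary allylic alcohol with the (E)-alkene and the silyl ether intact.

Step 5
Reactants: 8 (2E,5S,6E)-5-(tert-butyldimethylsilyloxy)-3-methyl-7-phenylhepta-2,6-dien-1-ol
Product: 9 (2E,5S,6E)-5-(tert-butyldimethylsilyloxy)-3-methyl-7-phenylhepta-2,6-dienal
Conditions: activated MnO2 (excess), CH2Cl2, rt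
Reagents that add atoms: none
Why: MnO2 allylic oxidation is selective for the primary allylic alcohol, stops at the aldehyde and keeps the (E)-geometry of the trisubstituted enal.

Step 6
Reactants: 9 (2E,5S,6E)-5-(tert-butyldimethylsilyloxy)-3-methyl-7-phenylhepta-2,6-dienal; 3 1-methoxy-3-methyl-1-(tert-butyldimethylsilyloxy)buta-1,3-diene
Product: 11 methyl (2E,5S,6E,9S,10E)-9-(tert-butyldimethylsilyloxy)-5-hydroxy-3,7-dimethyl-11-phenylundeca-2,6,10-trienoate, via trichlorosilyl ether 10 (not isolated)
Conditions: SiCl4 (1.1 equiv), (S,S)-bisphosphoramide (5 mol%), i-Pr2NEt (10 mol%), CH2Cl2, −78 °C; aqueous NaHCO3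
Reagents that add atoms: silicon tetrachloride, Cl[Si](Cl)(Cl)Cl (silicon and chlorine only in intermediate 10)
Why: The same Lewis-base-activated vinylogous Mukaiyama aldol, now on the β,β-disubstituted enal, adds the γ-CH2 of 3 in 1,2-fashion to the Si face, so the C2 carbinol is formed (S) under catalyst control (the C8 stereocentre is too remote to interfere) together with the second (E)-enoate.

Step 7
Reactants: 11 methyl (2E,5S,6E,9S,10E)-9-(tert-butyldimethylsilyloxy)-5-hydroxy-3,7-dimethyl-11-phenylundeca-2,6,10-trienoate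
Product: 12 (2E,5S,6E,9S,10E)-9-(tert-butyldimethylsilyloxy)-3,7-dimethyl-11-phenylundeca-2,6,10-triene-1,5-diol
Conditions: i-Bu2AlH (3.3 equiv), CH2Cl2, −78 °C; Rochelle salt
Reagents that add atoms: none
Why: Hydride reduction of the enoate (one equivalent is consumed by the free hydroxyl) gives the C6 primary allylic alcohol without affecting the alkenes, the silyl ether or the C2 stereocentre.

Step 8
Reactants: 12 (2E,5S,6E,9S,10E)-9-(tert-butyldimethylsilyloxy)-3,7-dimethyl-11-phenylundeca-2,6,10-triene-1,5-diol
Product: 13 (2E,5S,6E,9S,10E)-9-(tert-butyldimethylsilyloxy)-5-hydroxy-3,7-dimethyl-11-phenylundeca-2,6,10-trienal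
Conditions: TEMPO (10 mol%), PhI(OAc)2 (1.1 equiv), CH2Cl2, 0 °C to rt
Reagents that add atoms: none
Why: In this oxoammonium (TEMPO) oxidation the unhindered primary allylic alcohol reacts much faster than the secondary allylic C2 alcohol, and under anhydrous conditions the enal is not oxidised further.

Step 9
Reactants: 13 (2E,5S,6E,9S,10E)-9-(tert-butyldimethylsilyloxy)-5-hydroxy-3,7-dimethyl-11-phenylundeca-2,6,10-trienal
Product: 14 (2E,5S,6E,9S,10E)-9-(tert-butyldimethylsilyloxy)-3,7-dimethyl-1-oxo-11-phenylundeca-2,6,10-trien-5-yl acetate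
Conditions: Ac2O, pyridine, CH2Cl2, 0 °C to rt
Reagents that add atoms: acetic anhydride, CC(=O)OC(C)=O
Why: Pyridine-mediated acylation installs the C2 acetate of the target on the only free hydroxyl, with retention and without affecting the enal.

Step 10
Reactants: 14 (2E,5S,6E,9S,10E)-9-(tert-butyldimethylsilyloxy)-3,7-dimethyl-1-oxo-11-phenylundeca-2,6,10-trien-5-yl acetate
Product: 15 (2E,5S,6E,9S,10E)-9-hydroxy-3,7-dimethyl-1-oxo-11-phenylundeca-2,6,10-trien-5-yl acetate
Conditions: HF·pyridine, pyridine, THF, 0 °C to rt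
Reagents that add atoms: none
Why: Buffered fluoride desilylation cleaves the Si–O bond at C8 and leaves the allylic acetate, the enal and both stereocentres untouched.

Step 11
Reactants: 15 (2E,5S,6E,9S,10E)-9-hydroxy-3,7-dimethyl-1-oxo-11-phenylundeca-2,6,10-trien-5-yl acetate; 16 2-(bromomethyl)acrylic acid
Product: 17 (2E,5S,6E,9S,10E)-5-acetoxy-3,7-dimethyl-1-oxo-11-phenylundeca-2,6,10-trien-9-yl 2-(bromomethyl)prop-2-enoate
Conditions: DCC (1.2 equiv), DMAP (5 mol%), CH2Cl2, −20 to 0 °C
Reagents that add atoms: none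
Why: Steglich-type carbodiimide esterification acylates the secondary allylic C8 alcohol with retention through the O-acylisourea of 16, and the low temperature with only a trace of nucleophilic amine keeps the allylic bromide from being displaced.

Step 12
Reactants: 17 (2E,5S,6E,9S,10E)-5-acetoxy-3,7-dimethyl-1-oxo-11-phenylundeca-2,6,10-trien-9-yl 2-(bromomethyl)prop-2-enoate
Product: 18 (2E,5S,6E)-8-[(2S)-4-(bromomethyl)-5-oxo-2,5-dihydrofuran-2-yl]-3,7-dimethyl-1-oxoocta-2,6-dien-5-yl acetate
Conditions: RuCl2(H2IMes)(=CH-C6H4-2-O-i-Pr) (second-generation Hoveyda-Grubbs catalyst, 5–10 mol%), CH2Cl2 (0.01 M), 40 °C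
Reagents that add atoms: none
Why: Ring-closing metathesis in which the ruthenium alkylidene loads at the styryl alkene (styrene is expelled) and closes onto the 1,1-disubstituted acrylate to give the five-membered butenolide with the C7=C11 bond, while the trisubstituted alkenes and the enal do not engage and the phosphine-free catalyst spares the allylic bromide.

Step 13
Reactants: 18 (2E,5S,6E)-8-[(2S)-4-(bromomethyl)-5-oxo-2,5-dihydrofuran-2-yl]-3,7-dimethyl-1-oxoocta-2,6-dien-5-yl acetate
Product: 21 (2S,6R,7S,8S)-2-acetoxy-6-hydroxygermacra-1(10)E,4E,11(13)-trien-8,12-olide, via allylchromium dichloride 19 (not isolated), via chromium alkoxide 20 (not isolated)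
Conditions: CrCl2 (8 equiv), THF, rt, syringe-pump addition of 18 (final 0.003 M); cold pH 7 phosphate buffer, product used at once
Reagents that add atoms: chromium dichloride, [Cr+2].[Cl-].[Cl-] (chromium and chlorine only in intermediates 19 and 20)
Why: Two equivalents of CrCl2 (divalent chromium) reduce the C13–Br bond by two single-electron transfers to the allylchromium dichloride 19 (trivalent chromium), whose γ-carbon C7 adds to the chromium-bound C6 aldehyde through a six-membered chair (SE2', 1,2-addition), which shifts the butenolide double bond to the exocyclic C11=C13 position and leaves the alkoxide 20. This is a Nozaki–Hiyama–Kishi type Barbier allylation, and its closest known relatives are the CrCl2 closures of ten-membered germacranolide rings from 2-(bromomethyl)acrylate-type bromides and the intermolecular Barbier additions of 3-(bromomethyl)furan-2(5H)-ones that give trans-β,γ-disubstituted α-methylene lactones. The only ring closed is the ten-membered carbocycle, by C6–C7 bond formation in a 10-exo-trig attack on the aldehyde under high dilution; the lactone is already present, so the 8,12-olide regiochemistry is fixed beforehand. The C7 configuration is controlled by the C8 stereocentre of the planar butenolide, the aldehyde bonding on the face opposite the C9 substituent to give the trans-fused lactone, and the C6 configuration is controlled by the ring-locked geometry of the allylchromium (C8 trans to C13, hence equatorial in the chair) with the enal chain equatorial, which gives the 6,7-anti alcohol. The step needs γ- over α-attack, 1,2- over 1,4-addition, cyclisation over oligomerisation and no acyl shift to O6; these are secured respectively by the SE2' mode of allylchromium reagents, the oxophilic chromium at the unhindered enal, the few rotatable bonds left by two (E)-trisubstituted alkenes and the flat lactone, and the cold neutral work-up.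

Step 14
Reactants: 21 (2S,6R,7S,8S)-2-acetoxy-6-hydroxygermacra-1(10)E,4E,11(13)-trien-8,12-olide
Product: 22 (2S,4R,5R,6S,7S,8S)-2-acetoxy-4,5-epoxy-6-hydroxygermacra-1(10)E,11(13)-dien-8,12-olide
Conditions: VO(acac)2 (5 mol%), t-BuOOH (1.5 equiv, in decane), CH2Cl2, 0 °C
Reagents that add atoms: tert-butyl hydroperoxide, CC(C)(C)OO
Why: In this hydroxyl-directed epoxidation the C6 alkoxide on the vanadium tert-butylperoxo complex delivers oxygen only to the adjacent C4=C5 alkene (the remote C1=C10 and the electron-poor C11=C13 are left), on the outer face of the conformer in which H6 eclipses the alkene to avoid allylic 1,3-strain with the C15 methyl, which gives the threo (4R,5R) epoxy alcohol.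

Step 15
Reactants: 22 (2S,4R,5R,6S,7S,8S)-2-acetoxy-4,5-epoxy-6-hydroxygermacra-1(10)E,11(13)-dien-8,12-olide
Product: 23 (2S,4R,5R,6S,7R,8S)-2,6-diacetoxy-4,5-epoxygermacra-1(10)E,11(13)-dien-8,12-olide (CNP0270851.2)
Conditions: Ac2O, pyridine, DMAP (10 mol%), CH2Cl2, 0 °C
Reagents that add atoms: acetic anhydride, CC(=O)OC(C)=O
Why: Nucleophile-catalysed acylation of the secondary C6 alcohol under mild buffered conditions leaves the oxirane, the α-methylene lactone and the C2 acetate untouched and changes no stereocentre (the C6 and C7 descriptors change between 21, 22 and 23 only because the substituent priorities change).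

**Compound list**
1 | methyl 3-methylbut-2-enoate | COC(=O)C=C(C)C | starting material
2 | lithium 1-methoxy-3-methylbuta-1,3-dien-1-olate | C=C(C)C=C(OC)[O-].[Li+] | intermediate
3 | 1-methoxy-3-methyl-1-(tert-butyldimethylsilyloxy)buta-1,3-diene | C=C(C)C=C(OC)O[Si](C)(C)C(C)(C)C | intermediate
4 | (E)-cinnamaldehyde | O=C/C=C/c1ccccc1 | starting material
5 | trichlorosilyl ether of 6 | Cl[Si](Cl)(Cl)O[C@H](/C=C/c1ccccc1)C/C(C)=C/C(=O)OC | intermediate
6 | methyl (2E,5S,6E)-5-hydroxy-3-methyl-7-phenylhepta-2,6-dienoate | O[C@H](/C=C/c1ccccc1)C/C(C)=C/C(=O)OC | intermediate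
7 | methyl (2E,5S,6E)-5-(tert-butyldimethylsilyloxy)-3-methyl-7-phenylhepta-2,6-dienoate | CC(C)(C)[Si](C)(C)O[C@H](/C=C/c1ccccc1)C/C(C)=C/C(=O)OC | intermediate
8 | (2E,5S,6E)-5-(tert-butyldimethylsilyloxy)-3-methyl-7-phenylhepta-2,6-dien-1-ol | CC(C)(C)[Si](C)(C)O[C@H](/C=C/c1ccccc1)C/C(C)=C/CO | intermediate
9 | (2E,5S,6E)-5-(tert-butyldimethylsilyloxy)-3-methyl-7-phenylhepta-2,6-dienal | CC(C)(C)[Si](C)(C)O[C@H](/C=C/c1ccccc1)C/C(C)=C/C=O | intermediate
10 | trichlorosilyl ether of 11 | CC(C)(C)[Si](C)(C)O[C@H](/C=C/c1ccccc1)C/C(C)=C/[C@@H](O[Si](Cl)(Cl)Cl)C/C(C)=C/C(=O)OC | intermediate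
11 | methyl (2E,5S,6E,9S,10E)-9-(tert-butyldimethylsilyloxy)-5-hydroxy-3,7-dimethyl-11-phenylundeca-2,6,10-trienoate | CC(C)(C)[Si](C)(C)O[C@H](/C=C/c1ccccc1)C/C(C)=C/[C@@H](O)C/C(C)=C/C(=O)OC | intermediate
12 | (2E,5S,6E,9S,10E)-9-(tert-butyldimethylsilyloxy)-3,7-dimethyl-11-phenylundeca-2,6,10-triene-1,5-diol | CC(C)(C)[Si](C)(C)O[C@H](/C=C/c1ccccc1)C/C(C)=C/[C@@H](O)C/C(C)=C/CO | intermediate
13 | (2E,5S,6E,9S,10E)-9-(tert-butyldimethylsilyloxy)-5-hydroxy-3,7-dimethyl-11-phenylundeca-2,6,10-trienal | CC(C)(C)[Si](C)(C)O[C@H](/C=C/c1ccccc1)C/C(C)=C/[C@@H](O)C/C(C)=C/C=O | intermediate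
14 | (2E,5S,6E,9S,10E)-9-(tert-butyldimethylsilyloxy)-3,7-dimethyl-1-oxo-11-phenylundeca-2,6,10-trien-5-yl acetate | CC(C)(C)[Si](C)(C)O[C@H](/C=C/c1ccccc1)C/C(C)=C/[C@@H](OC(C)=O)C/C(C)=C/C=O | intermediate
15 | (2E,5S,6E,9S,10E)-9-hydroxy-3,7-dimethyl-1-oxo-11-phenylundeca-2,6,10-trien-5-yl acetate | O[C@H](/C=C/c1ccccc1)C/C(C)=C/[C@@H](OC(C)=O)C/C(C)=C/C=O | intermediate
16 | 2-(bromomethyl)acrylic acid | C=C(CBr)C(=O)O | starting material
17 | (2E,5S,6E,9S,10E)-5-acetoxy-3,7-dimethyl-1-oxo-11-phenylundeca-2,6,10-trien-9-yl 2-(bromomethyl)prop-2-enoate | C=C(CBr)C(=O)O[C@H](/C=C/c1ccccc1)C/C(C)=C/[C@@H](OC(C)=O)C/C(C)=C/C=O | intermediate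
18 | (2E,5S,6E)-8-[(2S)-4-(bromomethyl)-5-oxo-2,5-dihydrofuran-2-yl]-3,7-dimethyl-1-oxoocta-2,6-dien-5-yl acetate | O=C1O[C@H](C=C1CBr)C/C(C)=C/[C@@H](OC(C)=O)C/C(C)=C/C=O | intermediate
19 | C13 allylchromium dichloride derived from 18 | O=C1O[C@H](C=C1C[Cr](Cl)Cl)C/C(C)=C/[C@@H](OC(C)=O)C/C(C)=C/C=O | intermediate
20 | C6 dichlorochromium alkoxide of 21 | C=C1C(=O)O[C@H]2C/C(C)=C/[C@@H](OC(C)=O)C/C(C)=C/[C@@H](O[Cr](Cl)Cl)[C@H]12 | intermediate
21 | (2S,6R,7S,8S)-2-acetoxy-6-hydroxygermacra-1(10)E,4E,11(13)-trien-8,12-olide | C=C1C(=O)O[C@H]2C/C(C)=C/[C@@H](OC(C)=O)C/C(C)=C/[C@@H](O)[C@H]12 | intermediate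
22 | (2S,4R,5R,6S,7S,8S)-2-acetoxy-4,5-epoxy-6-hydroxygermacra-1(10)E,11(13)-dien-8,12-olide | C=C1C(=O)O[C@H]2C/C(C)=C/[C@@H](OC(C)=O)C[C@@]3(C)O[C@@H]3[C@@H](O)[C@H]12 | intermediate
23 | (2S,4R,5R,6S,7R,8S)-2,6-diacetoxy-4,5-epoxygermacra-1(10)E,11(13)-dien-8,12-olide (CNP0270851.2) | C=C1C(=O)O[C@H]2C/C(C)=C/[C@@H](OC(C)=O)C[C@@]3(C)O[C@@H]3[C@@H](OC(C)=O)[C@H]12 | target

**Step count**
Total steps: 15. Longest linear sequence: 15 steps (from compound 1; compounds 4 and 16 enter at steps 2 and 11).

**Steps most likely to fail**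

Step 13 (ten-membered Barbier closure). Three processes may go wrong. Reduction of the C13–Br bond may be followed by intermolecular addition or protonation instead of ring closure. Bonding may occur on the wrong butenolide face at C7. The lactone acyl group may shift to the new C6 alkoxide. The fallback sets out from 18 and comes back at 21; it makes the nucleophile isolable and runs the closure under catalysis.
- Borylation of the allylic bromide of 18 with bis(pinacolato)diboron under Pd2(dba)3 (zerovalent palladium) in toluene at 50 °C would give the butenolide C13 pinacol allylboronate F1.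
- 2-Carbonyl-substituted allylboronates add to aldehydes only slowly without activation, so F1 should survive purification.
- Sc(OTf)3-catalysed intramolecular allylboration at high dilution would then form the C6–C7 bond through the same closed chair with the same ring-locked geometry, so the same trans-fused, 6,7-anti outcome is expected; this macrocyclic variant is itself untested.
- The product is the C6 pinacol borate F2, in which O6 stays masked against acyl shift until buffered aqueous work-up releases 21.

Step 14 (directed epoxidation). Oxygen may be delivered to the wrong face of C4=C5 if the ring conformation overrides the allylic 1,3-strain preference. The Lewis-acidic vanadium may also trigger transannular opening of the new oxirane by the C1=C10 alkene, or acyl shift from O8 to the free O6. The fallback sets out from 12 and comes back at 22; it installs the oxirane before the carbocycle, under reagent control.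
- Sharpless asymmetric epoxidation of the primary allylic alcohol of 12 (Ti(Oi-Pr)4, D-(−)-diethyl tartrate, t-BuOOH, 4 Å sieves, CH2Cl2, −20 °C) would give the (4R,5R)-epoxy diol F3. The secondary C2 allylic alcohol, with a methyl cis to the carbinol carbon, is a slow substrate.
- The operations of steps 8 to 12 then follow: TEMPO/PhI(OAc)2 to the epoxy aldehyde F4, Ac2O/pyridine to the C2 acetate F5, AcOH-buffered Bu4NF to the C8 alcohol F6, carbodiimide esterification with 16 to the 2-(bromomethyl)acrylate F7, and ring-closing metathesis to the butenolide epoxy aldehyde F8.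
- CrCl2 closure of F8 as in step 13 gives 22 directly. The electrophile is now an α,β-epoxy aldehyde, the type for which ten-membered Barbier closures of germacranolides are established.
- The C6 configuration would have to be confirmed, because the oxirane-bearing α-carbon now also influences it.

Step 12 (ring-closing metathesis). The allylic bromide may decompose the ruthenium alkylidene, or the electron-poor 1,1-disubstituted acrylate alkene may fail to engage so that styryl homodimerisation takes over. The fallback sets out from 15 and comes back at 18; it introduces the bromide after the ring is closed.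
- Esterification of 15 with 2-[(tert-butyldimethylsilyloxy)methyl]acrylic acid (DCC, catalytic DMAP) would give the silyloxymethyl acrylate F9.
- Ring-closing metathesis with the same catalyst, which can now be heated in toluene, would give the 3-(silyloxymethyl)butenolide F10.
- HF·pyridine would give the 3-(hydroxymethyl)butenolide F11.
- Appel bromination (CBr4, PPh3, CH2Cl2, 0 °C) would give 18.

Further compounds
F1 | step 13 | butenolide C13 pinacol allylboronate | O=C1O[C@H](C=C1CB2OC(C)(C)C(C)(C)O2)C/C(C)=C/[C@@H](OC(C)=O)C/C(C)=C/C=O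
F2 | step 13 | C6 pinacol borate of 21 | C=C1C(=O)O[C@H]2C/C(C)=C/[C@@H](OC(C)=O)C/C(C)=C/[C@@H](OB3OC(C)(C)C(C)(C)O3)[C@H]12
F3 | step 14 | (4R,5R)-epoxy diol from 12 | CC(C)(C)[Si](C)(C)O[C@H](/C=C/c1ccccc1)C/C(C)=C/[C@@H](O)C[C@@]1(C)O[C@@H]1CO
F4 | step 14 | C2-hydroxy 4,5-epoxy aldehyde with C8 silyl ether | CC(C)(C)[Si](C)(C)O[C@H](/C=C/c1ccccc1)C/C(C)=C/[C@@H](O)C[C@@]1(C)O[C@@H]1C=O
F5 | step 14 | C2-acetoxy 4,5-epoxy aldehyde with C8 silyl ether | CC(C)(C)[Si](C)(C)O[C@H](/C=C/c1ccccc1)C/C(C)=C/[C@@H](OC(C)=O)C[C@@]1(C)O[C@@H]1C=O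
F6 | step 14 | C2-acetoxy 4,5-epoxy aldehyde with free C8 hydroxyl | O[C@H](/C=C/c1ccccc1)C/C(C)=C/[C@@H](OC(C)=O)C[C@@]1(C)O[C@@H]1C=O
F7 | step 14 | C8 2-(bromomethyl)acrylate of the epoxy aldehyde | C=C(CBr)C(=O)O[C@H](/C=C/c1ccccc1)C/C(C)=C/[C@@H](OC(C)=O)C[C@@]1(C)O[C@@H]1C=O
F8 | step 14 | 3-(bromomethyl)butenolide epoxy aldehyde | O=C1O[C@H](C=C1CBr)C/C(C)=C/[C@@H](OC(C)=O)C[C@@]2(C)O[C@@H]2C=O
F9 | step 12 | C8 2-[(tert-butyldimethylsilyloxy)methyl]acrylate of 15 | C=C(CO[Si](C)(C)C(C)(C)C)C(=O)O[C@H](/C=C/c1ccccc1)C/C(C)=C/[C@@H](OC(C)=O)C/C(C)=C/C=O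
F10 | step 12 | 3-[(tert-butyldimethylsilyloxy)methyl]butenolide enal | O=C1O[C@H](C=C1CO[Si](C)(C)C(C)(C)C)C/C(C)=C/[C@@H](OC(C)=O)C/C(C)=C/C=O
F11 | step 12 | 3-(hydroxymethyl)butenolide enal | O=C1O[C@H](C=C1CO)C/C(C)=C/[C@@H](OC(C)=O)C/C(C)=C/C=O
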